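Retrosynthesis cuts, in order: C13–C14 (vinyl group, Stille coupling on an enol triflate); C9–C11 (Giese addition of a C9 radical to but-3-en-2-one); the C18–O bond, traced back to a C18–Si bond made by C–H silylation of a 4,4-dimethyl precursor; and the C11=C12 bond of an andrographolide-derived 11-ene (ozonolysis), whose C11 later leaves as CO2.
Forward: rings A and B are taken intact from andrographolide; C19 is deoxygenated, the 8(17)-alkene becomes the C8 carbinol and the side chain is cut back to a C9 carboxyl. The only ring made is the oxasilolane O3–Si–C18–C4–C3, opened again by oxidation; the chain is then joined at C9–C11 and finished at C13–C14.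
Stereochemistry: C3, C5 and C10 come from andrographolide; C8 from epoxidation anti to the C10 methyl and hydride opening; C4 from the key step; C9 from radical addition anti to the axial C17 and C20 methyls.
Enabling feature: on ring A the equatorial C3 oxygen is gauche to the equatorial C4 methyl, so an O3–Si–H unit reaches a C–H bond of that methyl through a five-membered ring, while the axial C4 methyl is screened by the syn-axial C10 methyl.
Key step: step 10

Remark: labdane numbering is kept for all compounds, also after degradation (C17 = methyl on C8, C18 = equatorial and C19 = axial substituent on C4, C20 = methyl on C10); syn and anti refer to C20. The target is taken exactly as drawn, with the C9 side chain axial and anti to C20, and the 8(17)-epoxidation is assumed to occur on the ring-B face opposite C20, as is usual for labd-8(17)-enes.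

Step 1
Reactants: 1 andrographolide
Product: 2 14-deoxy-11,12-didehydroandrographolide (11E-ene conjugated with the butenolide; 3,19-diol and 8(17)-alkene unchanged)
Conditions: Al2O3 (neutral), pyridine, reflux
Reagents that add atoms: none
Why: Base-mediated dehydration (vinylogous 1,4-elimination of the allylic C14 hydroxyl with loss of a C11 proton) is the established conversion of 1 into 2 and places an E double bond at C11–C12, where the chain can later be cut to leave a single carbon on C9; no stereocentre is created.

Step 2
Reactants: 2 14-deoxy-11,12-didehydroandrographolide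
Product: 3 19-deoxy-19-iodo-14-deoxy-11,12-didehydroandrographolide (axial C4–CH2I; C3 hydroxyl free)
Conditions: PPh3, I2, imidazole (premixed), toluene, 80 °C
Reagents that add atoms: iodine, II
Why: Garegg–Samuelsson iodination should select the primary C19 hydroxyl over the hindered secondary C3 hydroxyl, with iodide displacing phosphine oxide at the neopentyl carbon on heating; the premixed, imidazole-buffered reagent should leave the alkenes alone and no stereocentre is touched.

Step 3
Reactants: 3 19-iodide
Product: 4 8,17-epoxide of 3 (spiro-epoxide, oxygen on the ring-B face anti to C20)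
Conditions: mCPBA, NaHCO3, CH2Cl2, 0 °C
Reagents that add atoms: 3-chloroperoxybenzoic acid, O=C(OO)c1cccc(Cl)c1
Why: Prilezhaev epoxidation: the electron-rich 1,1-disubstituted 8(17)-alkene should react well before the lactone-conjugated diene or the neopentyl iodide, and the peracid approaches ring B on the face away from the axial C10 methyl, which sets C8 with its oxygen anti to C20.

Step 4
Reactants: 4 epoxy iodide
Product: 5 19-deoxy tetraol, ent-labda-11E,13Z-diene-3,8,15,16-tetraol (C4 gem-dimethyl; C8 hydroxyl equatorial and anti to C20, C17 methyl axial)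
Conditions: LiAlH4, THF, 0 °C → rt
Reagents that add atoms: none
Why: Hydride reduction with LiAlH4 opens the spiro-epoxide by SN2 attack at its CH2 (C8 keeps the epoxide configuration and becomes the tertiary carbinol with an axial C17 methyl), reduces the neopentyl iodide to the C19 methyl and the butenolide to the diol, the C11–C12 alkene being kept for the cleavage.

Step 5
Reactants: 5 tetraol
Product: 6 3,8,15,16-tetrakis(triethylsilyl) ether of 5
Conditions: TESOTf, 2,6-lutidine, CH2Cl2, −78 → 0 °C
Reagents that add atoms: triethylsilyl trifluoromethanesulfonate, CC[Si](CC)(CC)OS(=O)(=O)C(F)(F)F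
Why: Silylation with a silyl triflate and a hindered pyridine base caps tertiary as well as primary and secondary hydroxyls, so that the C8 oxygen is blocked before a carbonyl group is unmasked β to it; no stereocentre changes.

Step 6
Reactants: 6 tetrakis(triethylsilyl) ether
Product: 7 3,8-bis(triethylsilyloxy)-12,13,14,15,16-pentanor-ent-labdan-11-al (C9–CHO equatorial, C9 as in andrographolide)
Conditions: O3, CH2Cl2, −78 °C; then PPh3, −78 °C → rt
Reagents that add atoms: ozone, [O-][O+]=O
Why: Ozonolysis with reductive phosphine work-up cleaves both double bonds of the diene and leaves C11 on C9 as the aldehyde, silyl ethers being inert to ozone; any epimerisation at C9 is harmless because this centre is reset in step 15.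

Step 7
Reactants: 7 aldehyde
Product: 8 3,8-bis(triethylsilyloxy)-12,13,14,15,16-pentanor-ent-labdan-11-oic acid
Conditions: NaClO2, NaH2PO4, 2-methyl-2-butene, t-BuOH/H2O, 0 °C → rt
Reagents that add atoms: sodium chlorite, [Na+].[O-]Cl=O
Why: Pinnick oxidation takes hindered, enolisable aldehydes to acids in a weakly acidic buffer, under which the β-silyloxy group should not eliminate.

Step 8
Reactants: 8 acid
Product: 9 benzyl 3,8-bis(triethylsilyloxy)-12,13,14,15,16-pentanor-ent-labdan-11-oate
Conditions: BnBr, K2CO3, DMF, rt
Reagents that add atoms: benzyl bromide, BrCc1ccccc1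
Why: Carboxylate O-alkylation (SN2 at benzyl bromide) does not depend on access to the shielded C11 carbonyl and installs an ester that can later be removed by hydrogenolysis instead of hydrolysis.

Step 9
Reactants: 9 benzyl ester bis(silyl ether)
Product: 10 benzyl 3-hydroxy-8-(triethylsilyloxy)-12,13,14,15,16-pentanor-ent-labdan-11-oate (free equatorial C3 hydroxyl, C4 gem-dimethyl)
Conditions: PPTS (cat.), MeOH/CH2Cl2, 0 °C
Reagents that add atoms: none
Why: Acid-catalysed methanolysis of silyl ethers slows sharply with substitution at the carbinol carbon, so the secondary C3 triethylsilyl ether should be cleaved while the tertiary C8 triethylsilyl ether is retained (selective desilylation).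

Step 10
Reactants: 10 benzyl 3-hydroxy-8-(triethylsilyloxy) ester; 11 diethylsilane
Product: 13 benzyl ester oxasilolane (2,2-diethyl-1-oxa-2-silacyclopentane O3–Si–C18–C4–C3 fused to ring A; axial C19 methyl kept), via C3 diethyl(hydrido)silyl ether 12 (not isolated)
Conditions: [Ir(cod)OMe]2 (0.5 mol %), Et2SiH2, THF, rt; evaporate; [Ir(cod)OMe]2 (1 mol %), 3,4,7,8-tetramethyl-1,10-phenanthroline, norbornene, THF, 100 °C
Reagents that add atoms: none
Why: Iridium-catalysed dehydrogenative coupling of the equatorial C3 hydroxyl with Et2SiH2 gives the (hydrido)silyl ether 12; the phenanthroline-ligated iridium catalyst then adds the Si–H bond, the iridium silyl species cleaves a C–H bond of the C4 methyl γ to oxygen, and C–Si reductive elimination delivers the oxasilolane while norbornene takes up the hydrogen. The closest known reaction type is the hydroxyl-directed γ-C(sp3)–H silylation of (hydrido)silyl ethers, which has been applied to 3-hydroxy-4,4-dimethyl terpenoid esters. The single new ring, the five-membered 1-oxa-2-silacyclopentane, closes at the Si–C18 bond by intramolecular C–H silylation and is trans-fused to ring A with oxygen and CH2 both equatorial. C4 becomes stereogenic, and its configuration is fixed by which methyl reacts: the equatorial C3–O–Si tether reaches the equatorial methyl, and the syn-axial C10 methyl blocks approach to the axial C19 methyl. The step needs site selectivity for this primary C–H bond over the axial methyl, the secondary C1 and C2 and the tertiary C5 C–H bonds, and chemoselectivity against the ester. The preference of the catalyst for primary C–H bonds in five-membered closure, the C8 silyl ether without Si–H, the steric shielding of the C11 ester and removal of excess silane before heating should secure both.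

Step 11
Reactants: 13 oxasilolane
Product: 14 benzyl 3,18-dihydroxy-8-(triethylsilyloxy)-12,13,14,15,16-pentanor-ent-labdan-11-oate (C4: axial methyl, equatorial CH2OH)
Conditions: H2O2 (30 % aq.), KHCO3, THF/MeOH, 50 °C
Reagents that add atoms: hydrogen peroxide, OO
Why: Tamao–Fleming oxidation: peroxide adds to the alkoxysilane and C18 migrates from silicon to oxygen with the C4 centre untouched, so the oxasilolane opens to the 3,18-diol while the hindered benzyl ester and the tertiary silyl ether should survive the bicarbonate medium.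

Step 12
Reactants: 14 3,18-diol
Product: 15 18-O-tert-butyldimethylsilyl ether of 14 (C3 hydroxyl free)
Conditions: TBSCl, imidazole, CH2Cl2, 0 °C
Reagents that add atoms: tert-butyldimethylsilyl chloride, CC(C)(C)[Si](C)(C)Cl
Why: Silylation with TBSCl and imidazole is selective for the primary C18 hydroxyl over the secondary C3 hydroxyl that is flanked by the quaternary C4.

Step 13
Reactants: 15 C18 silyl ether
Product: 16 3-O-acetate of 15 (benzyl 3-acetoxy-18-TBS-oxy-8-TES-oxy ester)
Conditions: Ac2O, Et3N, DMAP (cat.), CH2Cl2, rt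
Reagents that add atoms: acetic anhydride, CC(=O)OC(C)=O
Why: DMAP-catalysed acylation (nucleophilic catalysis) esterifies the only free hydroxyl, the equatorial C3 alcohol.

Step 14
Reactants: 16 benzyl ester
Product: 17 3-acetoxy-18-(tert-butyldimethylsilyloxy)-8-(triethylsilyloxy)-12,13,14,15,16-pentanor-ent-labdan-11-oic acid
Conditions: H2 (1 atm), Pd/C, EtOAc, rt
Reagents that add atoms: none
Why: Catalytic hydrogenolysis cleaves the benzyl C–O bond under neutral conditions; the acetate and both silyl ethers are inert in ethyl acetate.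

Step 15
Reactants: 17 acid; 18 but-3-en-2-one
Product: 19 3-acetoxy-18-(tert-butyldimethylsilyloxy)-8-(triethylsilyloxy)-14,15-dinor-9-epi-ent-labdan-13-one (C9–CH2CH2COCH3 axial, anti to C17 and C20)
Conditions: Ir[dF(CF3)ppy]2(dtbbpy)PF6 (1 mol %), K2HPO4, DMF, blue LEDs, rt
Reagents that add atoms: none
Why: Photoredox decarboxylative Giese reaction: the excited iridium complex oxidises the carboxylate, loss of CO2 gives the planar secondary C9 radical, and this nucleophilic radical should add to the enone on the face opposite the axial C17 and C20 methyls, which sets C9 with the new chain axial (inverted relative to andrographolide), the C8 silyl ether preventing hemiketal formation with the new ketone.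

Step 16
Reactants: 19 methyl ketone
Product: 20 13(16)-en-13-yl trifluoromethanesulfonate of 19 (terminal enol triflate, CH2=C(OTf)–CH2CH2–C9)
Conditions: LiN(iPr)2, THF, −78 °C; then N-(5-chloro-2-pyridyl)bis(trifluoromethanesulfonimide) (Comins' reagent), −78 → −20 °C
Reagents that add atoms: N-(5-chloro-2-pyridyl)bis(trifluoromethanesulfonimide), Clc1ccc(nc1)N(S(=O)(=O)C(F)(F)F)S(=O)(=O)C(F)(F)F
Why: Kinetic enolisation of the methyl ketone at its methyl group (faster than deprotonation at C12 or of the acetate) followed by O-triflation with Comins' reagent at low temperature gives the terminal enol triflate.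

Step 17
Reactants: 20 enol triflate; 21 tributyl(vinyl)stannane
Product: 22 3-acetoxy-18-(tert-butyldimethylsilyloxy)-8-(triethylsilyloxy)-9-epi-ent-labda-13(16),14-diene
Conditions: Pd(PPh3)4 (5 mol %), LiCl, THF, 65 °C
Reagents that add atoms: none
Why: Stille coupling: oxidative addition of the alkenyl triflate to zerovalent palladium (assisted by LiCl), transmetalation of the vinyl group from tin and reductive elimination give the 2-substituted 1,3-diene without touching the acetate or silyl ethers.

Step 18
Reactants: 22 bis(silyl ether)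
Product: 23 CNP0313672.1, 3-acetoxy-9-epi-ent-labda-13(16),14-diene-8,18-diol
Conditions: HF·pyridine, pyridine, THF, 0 °C → rt
Reagents that add atoms: none
Why: Fluoride-induced desilylation with pyridine-buffered HF·pyridine removes the primary TBS and the tertiary TES ether under mildly acidic conditions, which should avoid acetyl migration from O3 to O18 and leave the diene and the tertiary alcohol intact.

Compound list
1 | andrographolide | C[C@@]12CC[C@H]([C@@]([C@H]1CCC(=C)[C@H]2C/C=C/3\[C@@H](COC3=O)O)(C)CO)O | starting material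
2 | 14-deoxy-11,12-didehydroandrographolide (3,19-dihydroxy-ent-labda-8(17),11E,13-trien-16,15-olide) | O=C3OCC=C3/C=C/[C@H]1[C@]2(C)CC[C@@H](O)[C@@](C)(CO)[C@H]2CCC1=C | intermediate
3 | 19-deoxy-19-iodo derivative of 2 (axial CH2I on C4, C3 hydroxyl free) | O=C3OCC=C3/C=C/[C@H]1[C@]2(C)CC[C@@H](O)[C@@](C)(CI)[C@H]2CCC1=C | intermediate
4 | 8,17-epoxide of 3 (epoxide oxygen anti to C20, C17 methylene syn) | O=C3OCC=C3/C=C/[C@H]1[C@]2(C)CC[C@@H](O)[C@@](C)(CI)[C@H]2CC[C@@]14CO4 | intermediate
5 | ent-labda-11E,13Z-diene-3,8,15,16-tetraol (C4 gem-dimethyl; C8 hydroxyl equatorial, anti to C20; C17 methyl axial) | OC/C=C(CO)/C=C/[C@H]1[C@]2(C)CC[C@@H](O)C(C)(C)[C@H]2CC[C@]1(C)O | intermediate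
6 | 3,8,15,16-tetrakis(triethylsilyl) ether of 5 | CC[Si](CC)(CC)OC/C=C(CO[Si](CC)(CC)CC)/C=C/[C@H]1[C@]2(C)CC[C@@H](O[Si](CC)(CC)CC)C(C)(C)[C@H]2CC[C@]1(C)O[Si](CC)(CC)CC | intermediate
7 | 3,8-bis(triethylsilyloxy)-12,13,14,15,16-pentanor-ent-labdan-11-al (C9 as in andrographolide) | O=C[C@H]1[C@]2(C)CC[C@@H](O[Si](CC)(CC)CC)C(C)(C)[C@H]2CC[C@]1(C)O[Si](CC)(CC)CC | intermediate
8 | 3,8-bis(triethylsilyloxy)-12,13,14,15,16-pentanor-ent-labdan-11-oic acid | OC(=O)[C@H]1[C@]2(C)CC[C@@H](O[Si](CC)(CC)CC)C(C)(C)[C@H]2CC[C@]1(C)O[Si](CC)(CC)CC | intermediate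
9 | benzyl ester of 8 | O=C(OCc1ccccc1)[C@H]1[C@]2(C)CC[C@@H](O[Si](CC)(CC)CC)C(C)(C)[C@H]2CC[C@]1(C)O[Si](CC)(CC)CC | intermediate
10 | benzyl 3-hydroxy-8-(triethylsilyloxy)-12,13,14,15,16-pentanor-ent-labdan-11-oate (key-step precursor) | O=C(OCc1ccccc1)[C@H]1[C@]2(C)CC[C@@H](O)C(C)(C)[C@H]2CC[C@]1(C)O[Si](CC)(CC)CC | intermediate
11 | diethylsilane | CC[SiH2]CC | starting material
12 | C3 O-diethyl(hydrido)silyl ether of 10 | O=C(OCc1ccccc1)[C@H]1[C@]2(C)CC[C@@H](O[SiH](CC)CC)C(C)(C)[C@H]2CC[C@]1(C)O[Si](CC)(CC)CC | intermediate
13 | oxasilolane: O3–SiEt2–C18 ring trans-fused at C3–C4, axial C19 methyl, benzyl ester and C8 triethylsilyl ether kept | O=C(OCc1ccccc1)[C@H]1[C@]2(C)CC[C@H]3O[Si](CC)(CC)C[C@]3(C)[C@H]2CC[C@]1(C)O[Si](CC)(CC)CC | intermediate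
14 | benzyl 3,18-dihydroxy-8-(triethylsilyloxy)-12,13,14,15,16-pentanor-ent-labdan-11-oate (equatorial CH2OH on C4) | O=C(OCc1ccccc1)[C@H]1[C@]2(C)CC[C@@H](O)[C@](C)(CO)[C@H]2CC[C@]1(C)O[Si](CC)(CC)CC | intermediate
15 | 18-O-tert-butyldimethylsilyl ether of 14 | O=C(OCc1ccccc1)[C@H]1[C@]2(C)CC[C@@H](O)[C@](C)(CO[Si](C)(C)C(C)(C)C)[C@H]2CC[C@]1(C)O[Si](CC)(CC)CC | intermediate
16 | 3-O-acetate of 15 | O=C(OCc1ccccc1)[C@H]1[C@]2(C)CC[C@@H](OC(C)=O)[C@](C)(CO[Si](C)(C)C(C)(C)C)[C@H]2CC[C@]1(C)O[Si](CC)(CC)CC | intermediate
17 | 3-acetoxy-18-(tert-butyldimethylsilyloxy)-8-(triethylsilyloxy)-12,13,14,15,16-pentanor-ent-labdan-11-oic acid | OC(=O)[C@H]1[C@]2(C)CC[C@@H](OC(C)=O)[C@](C)(CO[Si](C)(C)C(C)(C)C)[C@H]2CC[C@]1(C)O[Si](CC)(CC)CC | intermediate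
18 | but-3-en-2-one | CC(=O)C=C | starting material
19 | 3-acetoxy-18-(tert-butyldimethylsilyloxy)-8-(triethylsilyloxy)-14,15-dinor-9-epi-ent-labdan-13-one (C9 chain axial, anti to C17 and C20) | CC(=O)CC[C@@H]1[C@]2(C)CC[C@@H](OC(C)=O)[C@](C)(CO[Si](C)(C)C(C)(C)C)[C@H]2CC[C@]1(C)O[Si](CC)(CC)CC | intermediate
20 | terminal enol triflate of 19 (13(16)-en-13-yl trifluoromethanesulfonate) | C=C(OS(=O)(=O)C(F)(F)F)CC[C@@H]1[C@]2(C)CC[C@@H](OC(C)=O)[C@](C)(CO[Si](C)(C)C(C)(C)C)[C@H]2CC[C@]1(C)O[Si](CC)(CC)CC | intermediate
21 | tributyl(vinyl)stannane | C=C[Sn](CCCC)(CCCC)CCCC | starting material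
22 | 3-acetoxy-18-(tert-butyldimethylsilyloxy)-8-(triethylsilyloxy)-9-epi-ent-labda-13(16),14-diene | C=CC(=C)CC[C@@H]1[C@]2(C)CC[C@@H](OC(C)=O)[C@](C)(CO[Si](C)(C)C(C)(C)C)[C@H]2CC[C@]1(C)O[Si](CC)(CC)CC | intermediate
23 | CNP0313672.1, 3-acetoxy-9-epi-ent-labda-13(16),14-diene-8,18-diol | C=CC(=C)CC[C@@H]1[C@]2(C)CC[C@@H](OC(C)=O)[C@](C)(CO)[C@H]2CC[C@]1(C)O | target

Total step count: 18. Longest linear sequence: 18 steps (1 to 23).

Steps most likely to fail

Step 15. The hindered secondary C9 radical may add to the enone slowly, be reduced before it adds, or be trapped with poor facial discrimination; attack syn to the methyls would return the andrographolide configuration at C9. The fallback forms the C9–C11 bond at nickel instead of by free conjugate addition, so that a bulky alkylnickel species captures the radical on the open face. It sets out from acid 17: esterification with N-hydroxyphthalimide (DIC, DMAP, CH2Cl2) would give the N-(acyloxy)phthalimide F1. Decarboxylative Negishi-type alkyl–alkyl coupling (NiCl2·glyme, 4,4′-di-tert-butyl-2,2′-bipyridine, THF/DMF, rt) with the dialkylzinc prepared from 2-(2-bromoethyl)-2-methyl-1,3-dioxolane (Mg, then ZnCl2) would give the ethylene ketal F2. PPTS in wet acetone would then release the ketone, and the route is rejoined at 19.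

Step 4. Hydride attack or hydroalumination on the dienyl lactone may shift or saturate the C11–C12 double bond, so that the later cleavage would leave one carbon too many on C9; displacement of the C19 iodide by the C3 alkoxide is a second possible loss. The fallback cleaves first and reduces afterwards. It sets out from 4: ozonolysis with NaBH4 work-up would give the epoxy iodo diol F3, which carries C11 as a primary alcohol. LiAlH4 then has only the epoxide and the iodide to reduce and would give the triol F4, and TESOTf/2,6-lutidine would give the tris(triethylsilyl) ether F5. Swern oxidation, which converts primary triethylsilyl ethers directly into aldehydes while secondary and tertiary ones persist, would bring the material back to the route at aldehyde 7.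

Step 10. Cyclometalation may stall on this congested substrate, or the iridium hydride and silane may attack the ester, so that the (hydrido)silyl ether is returned or over-reduced; loss of site selectivity between the two C4 methyls is the lesser concern. The fallback reaches the same C18–H bond by oxime-directed palladation. It sets out from 10: Dess–Martin oxidation would give the C3 ketone F6 and NH2OH·HCl/NaOAc the (E)-oxime F7. Pd(OAc)2 (cat.) with PhI(OAc)2 in AcOH/Ac2O would acetylate the oxime and acetoxylate the equatorial C4 methyl, which lies in the plane of the oxime nitrogen, through a five-membered palladacycle, giving the 18-acetoxy O-acetyl oxime F8. This should be run at the lowest temperature that sustains turnover, to spare the C8 silyl ether. K2CO3/MeOH would give the 18-hydroxy oxime F9 and NaHSO3 in aqueous ethanol the 18-hydroxy 3-ketone F10. NaBH4 delivers hydride axially, away from the axial C4 methyl, to give the equatorial alcohol, and the route is rejoined at diol 14.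

Further compounds
F1 | step 15 | N-(acyloxy)phthalimide of acid 17 | O=C(ON1C(=O)c2ccccc2C1=O)[C@H]1[C@]2(C)CC[C@@H](OC(C)=O)[C@](C)(CO[Si](C)(C)C(C)(C)C)[C@H]2CC[C@]1(C)O[Si](CC)(CC)CC
F2 | step 15 | ethylene ketal of ketone 19 | CC1(OCCO1)CC[C@@H]1[C@]2(C)CC[C@@H](OC(C)=O)[C@](C)(CO[Si](C)(C)C(C)(C)C)[C@H]2CC[C@]1(C)O[Si](CC)(CC)CC
F3 | step 4 | 8,17-epoxy-19-iodo-12,13,14,15,16-pentanor-ent-labdane-3,11-diol | OC[C@H]1[C@]2(C)CC[C@@H](O)[C@@](C)(CI)[C@H]2CC[C@@]13CO3
F4 | step 4 | 12,13,14,15,16-pentanor-ent-labdane-3,8,11-triol | OC[C@H]1[C@]2(C)CC[C@@H](O)C(C)(C)[C@H]2CC[C@]1(C)O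
F5 | step 4 | 3,8,11-tris(triethylsilyl) ether of F4 | CC[Si](CC)(CC)OC[C@H]1[C@]2(C)CC[C@@H](O[Si](CC)(CC)CC)C(C)(C)[C@H]2CC[C@]1(C)O[Si](CC)(CC)CC
F6 | step 10 | benzyl 3-oxo-8-(triethylsilyloxy)-12,13,14,15,16-pentanor-ent-labdan-11-oate | O=C(OCc1ccccc1)[C@H]1[C@]2(C)CCC(=O)C(C)(C)[C@H]2CC[C@]1(C)O[Si](CC)(CC)CC
F7 | step 10 | (E)-oxime of F6 | O=C(OCc1ccccc1)[C@H]1[C@]2(C)CC/C(=N\O)C(C)(C)[C@H]2CC[C@]1(C)O[Si](CC)(CC)CC
F8 | step 10 | 18-acetoxy O-acetyl oxime | O=C(OCc1ccccc1)[C@H]1[C@]2(C)CC/C(=N\OC(C)=O)[C@](C)(COC(C)=O)[C@H]2CC[C@]1(C)O[Si](CC)(CC)CC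
F9 | step 10 | 18-hydroxy oxime | O=C(OCc1ccccc1)[C@H]1[C@]2(C)CC/C(=N\O)[C@](C)(CO)[C@H]2CC[C@]1(C)O[Si](CC)(CC)CC
F10 | step 10 | benzyl 18-hydroxy-3-oxo-8-(triethylsilyloxy)-12,13,14,15,16-pentanor-ent-labdan-11-oate | O=C(OCc1ccccc1)[C@H]1[C@]2(C)CCC(=O)[C@](C)(CO)[C@H]2CC[C@]1(C)O[Si](CC)(CC)CC
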